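**Plan**

- Numbering (chromanone core): O1, C2, C3, C4, C4a, C5–C8, C8a; ring A is the carbocycle, ring B the pyranone, ring C a temporary lactone. Retrosynthetic cuts, in order: C8–prenyl; the acyl–O5 bond of ring C (the C6 side-chain acid held as a lactone); C8–CH2(cyclobutyl); C3–C4 of ring B; O1–C2; C4a–CHO; the C=C of a coumarin.
- Enabling feature: C4 is an aryl ketone carbon on C4a, which lies between the oxygen-bearing C5 and C8a, and C2 is a methyl-bearing secondary ether carbon next to C3. Ring B therefore opens at C3–C4 to a C4a aldehyde and an (R)-but-3-yn-2-yl ether on O1.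
- Forward: ring A comes from phloroglucinol and ring C from a Pechmann condensation. Ring B closes by carbene-catalysed alkyne hydroacylation. The C8 arm is attached by Negishi coupling with a cyclobutylmethylzinc made from (+)-α-pinene. Ring A is then dearomatised by C8 prenylation and ring C is opened.
- Stereochemistry: the side-chain centre (S) comes from a ligand-controlled copper hydride reduction of the coumarin. C2 (R) comes from (S)-but-3-yn-2-ol by Mitsunobu inversion, and C3 (S) from hydrogenation anti to the C2 methyl (cis). The cyclobutane (1S,3R) comes from (+)-α-pinene, and C8 (R) from a chiral palladium allylation catalyst.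

Key step: step 7

Assumption: the ligand antipodes written in steps 3 and 17 are taken to give the configurations drawn; both antipodes of each ligand are commercial, so the other one is used if the sense of induction proves opposite.

**Step 1**
Reactants: 1 phloroglucinol; 2 ethyl 3-oxohexanoate
Product: 3 5,7-dihydroxy-4-propyl-2H-chromen-2-one
Conditions: conc. H2SO4, 0 °C → rt
Reagents that add atoms: none
Why: Pechmann condensation (transesterification, intramolecular hydroxyalkylation of the arene, dehydration) of a symmetric triol with a β-keto ester can give only this coumarin.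

**Step 2**
Reactants: 3 5,7-dihydroxy-4-propyl-2H-chromen-2-one
Product: 4 5,7-bis[(tert-butyldimethylsilyl)oxy]-4-propyl-2H-chromen-2-one
Conditions: TBSCl, imidazole, DMF, rt
Reagents that add atoms: tert-butyldimethylsilyl chloride, CC(C)(C)[Si](C)(C)Cl
Why: Standard silylation masks both phenols, which would otherwise quench the hydride catalyst and consume silane in step 3.

**Step 3**
Reactants: 4 5,7-bis[(tert-butyldimethylsilyl)oxy]-4-propyl-2H-chromen-2-one
Product: 6 (4S)-5,7-dihydroxy-4-propyl-3,4-dihydro-2H-chromen-2-one, via bis-silyl dihydrocoumarin 5 (not isolated)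
Conditions: Cu(OAc)2·H2O (3 mol%), (R)-DTBM-SEGPHOS (3 mol%), (EtO)2MeSiH, t-BuOH, toluene, 0 °C → rt; then TBAF, AcOH, THF, 0 °C
Reagents that add atoms: none
Why: Copper hydride asymmetric 1,4-reduction of a 4-substituted coumarin: the chiral bisphosphine directs hydride to one face of C4 and sets the 4S centre, tert-butanol protonates the copper enolate so that over-reduction to the lactol is limited, and buffered fluoride then removes both aryl silyl ethers.

**Step 4**
Reactants: 6 (4S)-5,7-dihydroxy-4-propyl-3,4-dihydro-2H-chromen-2-one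
Product: 7 (4S)-5,7-dihydroxy-2-oxo-4-propyl-3,4-dihydro-2H-chromene-8-carbaldehyde
Conditions: POCl3, DMF, MeCN, 0 °C → rt; then H2O, 40 °C
Reagents that add atoms: N,N-dimethylformamide, CN(C)C=O; water, O
Why: Vilsmeier–Haack formylation should favour C8, which is ortho to one hydroxyl and para to the other (the resorcinol orientation, as in the formylation of orcinol and of 5,7-dihydroxycoumarins), over C6, which lies between the two hydroxyls.

**Step 5**
Reactants: 7 (4S)-5,7-dihydroxy-2-oxo-4-propyl-3,4-dihydro-2H-chromene-8-carbaldehyde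
Product: 8 (4S)-5-(benzyloxy)-7-hydroxy-2-oxo-4-propyl-3,4-dihydro-2H-chromene-8-carbaldehyde
Conditions: BnBr (1.05 equiv), CsHCO3, MeCN, 60 °C
Reagents that add atoms: benzyl bromide, BrCc1ccccc1
Why: Williamson etherification under bicarbonate selects the 5-OH, which is para to the aldehyde and not hydrogen-bonded, over the chelated 7-OH (as in the 4-O-alkylation of 2,4-dihydroxybenzaldehyde), and leaves the lactone intact.

**Step 6**
Reactants: 8 (4S)-5-(benzyloxy)-7-hydroxy-2-oxo-4-propyl-3,4-dihydro-2H-chromene-8-carbaldehyde; 9 (S)-but-3-yn-2-ol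
Product: 10 (4S)-5-(benzyloxy)-7-[(2R)-but-3-yn-2-yloxy]-2-oxo-4-propyl-3,4-dihydro-2H-chromene-8-carbaldehyde
Conditions: PPh3, DIAD, THF, 0 °C → rt
Reagents that add atoms: none
Why: Mitsunobu etherification of the acidic salicylaldehyde-type phenol with a secondary propargylic alcohol proceeds by SN2 displacement, so the (S)-alcohol gives the (R)-ether that becomes C2.

**Step 7**
Reactants: 10 (4S)-5-(benzyloxy)-7-[(2R)-but-3-yn-2-yloxy]-2-oxo-4-propyl-3,4-dihydro-2H-chromene-8-carbaldehyde
Product: 11 (4S,8R)-5-(benzyloxy)-8-methyl-9-methylidene-4-propyl-3,4,8,9-tetrahydro-2H,10H-pyrano[2,3-f]chromene-2,10-dione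
Conditions: 3-mesityl-5,6,7,8-tetrahydro-4H-cyclohepta[d]thiazol-3-ium perchlorate (10 mol%), K2CO3 (20 mol%), THF (0.02 M), 70 °C
Reagents that add atoms: none
Why: The carbene freed from the thiazolium salt adds to the C4 aldehyde and proton transfer gives the enaminol (Breslow intermediate), whose nucleophilic carbon bonds to the internal alkyne carbon (C3) while its O–H proton passes to the terminal carbon in a concerted Conia-ene-like transition state; collapse of the adduct releases the carbene and the exocyclic enone. The closest known reaction is the carbene-catalysed intramolecular hydroacylation of unactivated alkynes in 2-propargyloxybenzaldehydes to 3-alkylidenechroman-4-ones. Ring B closes in the 6-exo-dig mode through the new C3–C4 bond. No stereocentre is created; C2 (R) is not a reacting atom and its propargylic C–H is not acidic enough for the substoichiometric carbonate. The step needs the unimolecular closure to outrun Stetter addition of a second enaminol to the product enone, benzoin coupling and base-induced migration of the exocyclic double bond into the ring: the aldehyde carbon sits between two oxygen-bearing ring carbons (C5 and C8a), which makes its enaminol too hindered for bimolecular reactions, and high dilution and immediate hydrogenation of 11 support this.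

**Step 8**
Reactants: 11 (4S,8R)-5-(benzyloxy)-8-methyl-9-methylidene-4-propyl-3,4,8,9-tetrahydro-2H,10H-pyrano[2,3-f]chromene-2,10-dione
Product: 12 (4S,8R,9S)-5-hydroxy-8,9-dimethyl-4-propyl-3,4,8,9-tetrahydro-2H,10H-pyrano[2,3-f]chromene-2,10-dione
Conditions: H2 (1 atm), 10% Pd/C, EtOAc, rt
Reagents that add atoms: none
Why: Heterogeneous hydrogenation with concurrent benzyl ether hydrogenolysis: the C2 methyl sits pseudo-axial to avoid allylic strain with the methylidene group, so hydrogen adds from the opposite face and the new C3 methyl ends cis to it (C3 = S), a kinetic product that is not exposed to base.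

**Step 9**
Reactants: 12 (4S,8R,9S)-5-hydroxy-8,9-dimethyl-4-propyl-3,4,8,9-tetrahydro-2H,10H-pyrano[2,3-f]chromene-2,10-dione
Product: 13 (4S,8R,9S)-5-hydroxy-6-iodo-8,9-dimethyl-4-propyl-3,4,8,9-tetrahydro-2H,10H-pyrano[2,3-f]chromene-2,10-dione
Conditions: NIS, TsOH·H2O (10 mol%), MeCN, 0 °C
Reagents that add atoms: N-iodosuccinimide, O=C1CCC(=O)N1I
Why: Electrophilic aromatic iodination can occur only at the single free ring carbon (target C8), which is ortho to the free phenol, and the mild acid should not epimerise C3.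

**Step 10**
Reactants: 14 (1R,5R)-(+)-α-pinene
Product: 15 (1R,5R)-(+)-verbenone
Conditions: t-BuOOH, Cr(CO)6 (cat.), MeCN, reflux
Reagents that add atoms: tert-butyl hydroperoxide, CC(C)(C)OO
Why: Chromium-catalysed allylic oxidation converts the ring CH2 next to the trisubstituted alkene into the enone carbonyl without touching the bridgehead stereocentres.

**Step 11**
Reactants: 15 (1R,5R)-(+)-verbenone
Product: 16 (1R,3S)-3-acetyl-2,2-dimethylcyclobutane-1-carboxylic acid
Conditions: RuCl3·xH2O (2 mol%), NaIO4, CCl4/MeCN/H2O, rt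
Reagents that add atoms: sodium periodate, [Na+].[O-]I(=O)(=O)=O; water, O
Why: Ruthenium tetroxide cleavage of the enone C=C gives the methyl ketone and an α-keto acid that is cleaved further with loss of CO2, so the cis-1,3-disubstituted cyclobutane is released with both pinene stereocentres intact.

**Step 12**
Reactants: 16 (1R,3S)-3-acetyl-2,2-dimethylcyclobutane-1-carboxylic acid
Product: 17 methyl (1R,3S)-3-acetyl-2,2-dimethylcyclobutane-1-carboxylate
Conditions: TMSCHN2, MeOH/toluene, 0 °C
Reagents that add atoms: trimethylsilyldiazomethane, C[Si](C)(C)C=[N+]=[N-]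
Why: Diazoalkane esterification is neutral, so the epimerisable centre next to the ketone is not disturbed.

**Step 13**
Reactants: 17 methyl (1R,3S)-3-acetyl-2,2-dimethylcyclobutane-1-carboxylate
Product: 18 methyl (1R,3R)-2,2-dimethyl-3-(prop-1-en-2-yl)cyclobutane-1-carboxylate
Conditions: Zn, CH2Br2, TiCl4, THF/CH2Cl2, 0 °C → rt
Reagents that add atoms: dibromomethane, BrCBr
Why: Takai–Lombardo methylenation is non-basic and selective for a ketone over an ester, so the isopropenyl group is formed without enolisation and the cis relationship is kept.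

**Step 14**
Reactants: 18 methyl (1R,3R)-2,2-dimethyl-3-(prop-1-en-2-yl)cyclobutane-1-carboxylate
Product: 19 [(1R,3R)-2,2-dimethyl-3-(prop-1-en-2-yl)cyclobutyl]methanol
Conditions: LiAlH4, Et2O, 0 °C; then H2O, 15% NaOH
Reagents that add atoms: none
Why: Hydride reduction of the ester to the primary alcohol leaves the isolated alkene and both ring stereocentres untouched.

**Step 15**
Reactants: 19 [(1R,3R)-2,2-dimethyl-3-(prop-1-en-2-yl)cyclobutyl]methanol
Product: 20 (1R,3R)-1-(iodomethyl)-2,2-dimethyl-3-(prop-1-en-2-yl)cyclobutane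
Conditions: I2, PPh3, imidazole, CH2Cl2, 0 °C → rt
Reagents that add atoms: iodine, II
Why: Appel-type iodination displaces the activated primary oxygen by SN2, so no cyclobutylcarbinyl cation forms and the ring cannot expand.

**Step 16**
Reactants: 13 (4S,8R,9S)-5-hydroxy-6-iodo-8,9-dimethyl-4-propyl-3,4,8,9-tetrahydro-2H,10H-pyrano[2,3-f]chromene-2,10-dione; 20 (1R,3R)-1-(iodomethyl)-2,2-dimethyl-3-(prop-1-en-2-yl)cyclobutane
Product: 22 (4S,8R,9S)-6-{[(1S,3R)-2,2-dimethyl-3-(prop-1-en-2-yl)cyclobutyl]methyl}-5-hydroxy-8,9-dimethyl-4-propyl-3,4,8,9-tetrahydro-2H,10H-pyrano[2,3-f]chromene-2,10-dione, via alkylzinc iodide 21 (not isolated)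
Conditions: 20, Zn dust, LiCl, THF, 40 °C; then 13, Pd(OAc)2 (3 mol%), SPhos (6 mol%), THF, rt → 40 °C, slow addition of 21
Reagents that add atoms: none
Why: Negishi coupling of a primary alkylzinc halide, made by LiCl-assisted zinc insertion, with a di-ortho-substituted aryl iodide under a bulky biarylphosphine tolerates ketone, lactone and the free phenol (alkylzinc halides are protonated only slowly by phenols), and β-hydride elimination is disfavoured because it would give a methylenecyclobutane.

**Step 17**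
Reactants: 22 (4S,8R,9S)-6-{[(1S,3R)-2,2-dimethyl-3-(prop-1-en-2-yl)cyclobutyl]methyl}-5-hydroxy-8,9-dimethyl-4-propyl-3,4,8,9-tetrahydro-2H,10H-pyrano[2,3-f]chromene-2,10-dione
Product: 24 (3S)-3-[(2R,3S,8R)-8-{[(1S,3R)-2,2-dimethyl-3-(prop-1-en-2-yl)cyclobutyl]methyl}-5-hydroxy-2,3-dimethyl-8-(3-methylbut-2-en-1-yl)-4,7-dioxo-3,4,7,8-tetrahydro-2H-chromen-6-yl]hexanoic acid, via dienone enol lactone 23 (not isolated)
Conditions: Pd2(dba)3·CHCl3 (2.5 mol%), (R,R)-DACH-phenyl Trost ligand (7.5 mol%), tert-butyl prenyl carbonate, toluene, 0 °C → rt; then LiOH, THF/H2O, 0 °C; then 1 M HCl to pH 3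
Reagents that add atoms: tert-butyl 3-methylbut-2-en-1-yl carbonate, CC(C)=CCOC(=O)OC(C)(C)C; lithium hydroxide, [Li+].[OH-]
Why: Tsuji–Trost asymmetric allylic alkylation run in the dearomatising sense: the carbonate ionises to a π-prenylpalladium cation and tert-butoxide, the resulting phenoxide is attacked at its only accessible ortho carbon (C8; the other ortho carbon is the congested ring-fusion carbon C6 and the para carbon carries the acyl group) by the unsubstituted allyl terminus, O-prenylation is reversible under the catalyst, the chiral ligand sets the quaternary centre C8 (R), and the activated enol lactone is then opened by cold hydroxide to the vinylogous acid and the free carboxylic acid.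

**Compound list**

1 | phloroglucinol | Oc1cc(O)cc(O)c1 | starting material
2 | ethyl 3-oxohexanoate | CCCC(=O)CC(=O)OCC | starting material
3 | 5,7-dihydroxy-4-propyl-2H-chromen-2-one | CCCC1=CC(=O)Oc2cc(O)cc(O)c12 | intermediate
4 | 5,7-bis[(tert-butyldimethylsilyl)oxy]-4-propyl-2H-chromen-2-one | CCCC1=CC(=O)Oc2cc(O[Si](C)(C)C(C)(C)C)cc(O[Si](C)(C)C(C)(C)C)c12 | intermediate
5 | (4S)-5,7-bis[(tert-butyldimethylsilyl)oxy]-4-propyl-3,4-dihydro-2H-chromen-2-one | CCC[C@H]1CC(=O)Oc2cc(O[Si](C)(C)C(C)(C)C)cc(O[Si](C)(C)C(C)(C)C)c21 | intermediate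
6 | (4S)-5,7-dihydroxy-4-propyl-3,4-dihydro-2H-chromen-2-one | CCC[C@H]1CC(=O)Oc2cc(O)cc(O)c21 | intermediate
7 | (4S)-5,7-dihydroxy-2-oxo-4-propyl-3,4-dihydro-2H-chromene-8-carbaldehyde | CCC[C@H]1CC(=O)Oc2c(C=O)c(O)cc(O)c21 | intermediate
8 | (4S)-5-(benzyloxy)-7-hydroxy-2-oxo-4-propyl-3,4-dihydro-2H-chromene-8-carbaldehyde | CCC[C@H]1CC(=O)Oc2c(C=O)c(O)cc(OCc3ccccc3)c21 | intermediate
9 | (S)-but-3-yn-2-ol | C[C@H](O)C#C | starting material
10 | (4S)-5-(benzyloxy)-7-[(2R)-but-3-yn-2-yloxy]-2-oxo-4-propyl-3,4-dihydro-2H-chromene-8-carbaldehyde | CCC[C@H]1CC(=O)Oc2c(C=O)c(O[C@H](C)C#C)cc(OCc3ccccc3)c21 | intermediate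
11 | (4S,8R)-5-(benzyloxy)-8-methyl-9-methylidene-4-propyl-3,4,8,9-tetrahydro-2H,10H-pyrano[2,3-f]chromene-2,10-dione | CCC[C@H]1CC(=O)Oc2c3c(cc(OCc4ccccc4)c21)O[C@H](C)C(=C)C3=O | intermediate
12 | (4S,8R,9S)-5-hydroxy-8,9-dimethyl-4-propyl-3,4,8,9-tetrahydro-2H,10H-pyrano[2,3-f]chromene-2,10-dione | CCC[C@H]1CC(=O)Oc2c3c(cc(O)c21)O[C@H](C)[C@H](C)C3=O | intermediate
13 | (4S,8R,9S)-5-hydroxy-6-iodo-8,9-dimethyl-4-propyl-3,4,8,9-tetrahydro-2H,10H-pyrano[2,3-f]chromene-2,10-dione | CCC[C@H]1CC(=O)Oc2c3c(c(I)c(O)c21)O[C@H](C)[C@H](C)C3=O | intermediate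
14 | (1R,5R)-(+)-α-pinene | CC1=CC[C@@H]2C[C@H]1C2(C)C | starting material
15 | (1R,5R)-(+)-verbenone | CC1=CC(=O)[C@@H]2C[C@H]1C2(C)C | intermediate
16 | (1R,3S)-3-acetyl-2,2-dimethylcyclobutane-1-carboxylic acid (cis-pinononic acid) | CC(=O)[C@H]1C[C@@H](C(=O)O)C1(C)C | intermediate
17 | methyl (1R,3S)-3-acetyl-2,2-dimethylcyclobutane-1-carboxylate | CC(=O)[C@H]1C[C@@H](C(=O)OC)C1(C)C | intermediate
18 | methyl (1R,3R)-2,2-dimethyl-3-(prop-1-en-2-yl)cyclobutane-1-carboxylate | C=C(C)[C@H]1C[C@@H](C(=O)OC)C1(C)C | intermediate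
19 | [(1R,3R)-2,2-dimethyl-3-(prop-1-en-2-yl)cyclobutyl]methanol | C=C(C)[C@H]1C[C@@H](CO)C1(C)C | intermediate
20 | (1R,3R)-1-(iodomethyl)-2,2-dimethyl-3-(prop-1-en-2-yl)cyclobutane | C=C(C)[C@H]1C[C@@H](CI)C1(C)C | intermediate
21 | {[(1R,3R)-2,2-dimethyl-3-(prop-1-en-2-yl)cyclobutyl]methyl}zinc iodide | C=C(C)[C@H]1C[C@@H](C[Zn]I)C1(C)C | intermediate
22 | (4S,8R,9S)-6-{[(1S,3R)-2,2-dimethyl-3-(prop-1-en-2-yl)cyclobutyl]methyl}-5-hydroxy-8,9-dimethyl-4-propyl-3,4,8,9-tetrahydro-2H,10H-pyrano[2,3-f]chromene-2,10-dione | CCC[C@H]1CC(=O)Oc2c3c(c(C[C@@H]4C[C@H](C(C)=C)C4(C)C)c(O)c21)O[C@H](C)[C@H](C)C3=O | intermediate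
23 | (4S,6R,8R,9S)-6-{[(1S,3R)-2,2-dimethyl-3-(prop-1-en-2-yl)cyclobutyl]methyl}-8,9-dimethyl-6-(3-methylbut-2-en-1-yl)-4-propyl-3,4,8,9-tetrahydro-2H-pyrano[2,3-f]chromene-2,5,10(6H)-trione | C=C(C)[C@H]1C[C@@H](C[C@@]2(CC=C(C)C)C(=O)C4=C(OC(=O)C[C@@H]4CCC)C3=C2O[C@H](C)[C@H](C)C3=O)C1(C)C | intermediate
24 | (3S)-3-[(2R,3S,8R)-8-{[(1S,3R)-2,2-dimethyl-3-(prop-1-en-2-yl)cyclobutyl]methyl}-5-hydroxy-2,3-dimethyl-8-(3-methylbut-2-en-1-yl)-4,7-dioxo-3,4,7,8-tetrahydro-2H-chromen-6-yl]hexanoic acid | C=C(C)[C@H]1C[C@@H](C[C@@]2(CC=C(C)C)C(=O)C([C@@H](CCC)CC(=O)O)=C(O)C3=C2O[C@H](C)[C@H](C)C3=O)C1(C)C | target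

**Step count**

Total: 17 steps. Longest linear sequence: 11 steps (steps 1–9, 16 and 17, from phloroglucinol); the cyclobutane branch (steps 10–15) joins at step 16.

**Steps most likely to fail**

Step 17. The phenoxide–allylpalladium ion pair may collapse at oxygen instead of carbon. The chiral ligand may exert little facial bias on a nucleophile whose resident stereocentres are remote. The C-prenylated dienone may also re-ionise under the catalyst and lose its configuration at C8. The fallback sets out from 22 and returns at 24. The lithium phenoxide of 22 (LiHMDS, toluene, 0 °C) is alkylated with prenyl bromide; a contact ion pair in a non-polar solvent favours ortho C-alkylation. This gives 23 together with the C6 epimer of 23 F1. Hydrolysis with cold LiOH as in step 17 gives 24 and 8-epi-24 F2, and the two acids are separated by preparative HPLC.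

Step 7. Carbene addition to the doubly ortho-substituted aldehyde may be slow. The product enone may be intercepted by a second enaminol (Stetter addition). The exocyclic double bond may migrate into the ring under the basic conditions, which would erase C2. The fallback sets out from 10 and returns at 11. Nickel-catalysed reductive cyclisation of the ynal (Ni(cod)2, PBu3, Et3SiH, THF) forms the same C3–C4 bond with the same exo closure and gives the triethylsilyl ether of the 4-hydroxy-3-methylidene tricycle F3. TBAF frees the allylic alcohol F4, and Dess–Martin periodinane buffered with NaHCO3 oxidises it to 11 without base.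

Step 8. Palladium hydride may isomerise the methylidene enone to the achiral-at-C2 chromone before hydrogen is added. Facial selectivity may be insufficient, giving the trans isomer. The aryl ketone may be over-reduced. The fallback sets out from 11 and returns at 12. Conjugate hydride addition with [(Ph3P)CuH]6 in wet toluene, with kinetic protonation of the copper enolate on the face anti to the C2 methyl, gives the cis-2,3-dimethyl benzyl ether F5. Separate hydrogenolysis (H2, Pd/C, EtOAc) of F5 then gives 12.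

**Further compounds**

F1 | step 17 | C6 epimer of dienone enol lactone 23 | C=C(C)[C@H]1C[C@@H](C[C@]2(CC=C(C)C)C(=O)C4=C(OC(=O)C[C@@H]4CCC)C3=C2O[C@H](C)[C@H](C)C3=O)C1(C)C
F2 | step 17 | 8-epi-24 | C=C(C)[C@H]1C[C@@H](C[C@]2(CC=C(C)C)C(=O)C([C@@H](CCC)CC(=O)O)=C(O)C3=C2O[C@H](C)[C@H](C)C3=O)C1(C)C
F3 | step 7 | (4S,8R)-5-(benzyloxy)-8-methyl-9-methylidene-4-propyl-10-[(triethylsilyl)oxy]-3,4,9,10-tetrahydro-2H,8H-pyrano[2,3-f]chromen-2-one (C10 epimers) | CCC[C@H]1CC(=O)Oc2c3c(cc(OCc4ccccc4)c21)O[C@H](C)C(=C)C3O[Si](CC)(CC)CC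
F4 | step 7 | (4S,8R)-5-(benzyloxy)-10-hydroxy-8-methyl-9-methylidene-4-propyl-3,4,9,10-tetrahydro-2H,8H-pyrano[2,3-f]chromen-2-one (C10 epimers) | CCC[C@H]1CC(=O)Oc2c3c(cc(OCc4ccccc4)c21)O[C@H](C)C(=C)C3O
F5 | step 8 | (4S,8R,9S)-5-(benzyloxy)-8,9-dimethyl-4-propyl-3,4,8,9-tetrahydro-2H,10H-pyrano[2,3-f]chromene-2,10-dione | CCC[C@H]1CC(=O)Oc2c3c(cc(OCc4ccccc4)c21)O[C@H](C)[C@H](C)C3=O
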